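Target: (6S)-ε,ψ-carotene (carotenoid numbering: ring A = C1–C6, chain C7…C15, C15′…C1′). Ring A is the only ring and is bought as a cyclohexenone, so no ring is formed in the route.
Last operation: the C8–C9 single bond and the C9=C10 double bond are made in one flask from three components: a C11 alkenyl iodide (C1–C8), 1,1-diborylethane (C9 plus methyl C19) and a C27 polyenal (C10–C1′).
Enabling feature: C9 is the methyl-bearing sp2 carbon between the C7=C8 vinylene on ring A and C10–H, an alkene terminus with two carbon substituents. It maps onto a CH3–C(B)2 carbon: one boron is spent on olefination of the C10 aldehyde, the other on cross-coupling to C8.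
C11 iodide: C6 is set by CBS reduction of the enone and suprafacial Still–Wittig [2,3] transfer of the C–O chirality into the C6–C7 bond, followed by oxidation and Takai iodo-olefination (E-C7=C8).
C27 polyenal: pseudoionone → C15 Wittig salt; mono-Wittig with the C10 dialdehyde → C25 aldehyde; C2 Wittig homologation.
Key step: step 10

Assumption: the ring stereocentre of the given SMILES works out as (6S) (priorities C5 > C1 > C7 > H). Commercial pseudoionone is taken as its (3E,5E) isomer, and residual 5Z material should be removed when the C15 phosphonium salt is crystallised.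

Step 1
Reactants: 1 2,4,4-trimethylcyclohex-2-en-1-one
Product: 2 (R)-2,4,4-trimethylcyclohex-2-en-1-ol
Conditions: (S)-2-methyl-CBS-oxazaborolidine (10 mol %), BH3·SMe2, THF, −20 °C; then MeOH
Reagents that add atoms: none
Why: Corey–Bakshi–Shibata reduction: the ketone should bind to the catalyst boron with its larger C2(CH3)=C3 flank away from the B-methyl group, so that the borane held on nitrogen delivers hydride to one face and sets the (R)-carbinol (same sense as aryl methyl ketones with this catalyst antipode), while catalysed 1,2-reduction outruns hydroboration of the trisubstituted alkene.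

Step 2
Reactants: 2 (R)-2,4,4-trimethylcyclohex-2-en-1-ol
Product: 3 (R)-tributyl{[(2,4,4-trimethylcyclohex-2-en-1-yl)oxy]methyl}stannane
Conditions: KH, THF, 0 °C; Bu3SnCH2I, 0 → 23 °C
Reagents that add atoms: tributyl(iodomethyl)stannane, CCCC[Sn](CCCC)(CCCC)CI
Why: Williamson ether synthesis on a primary iodide; the C–O stereocentre is not involved and stays (R).

Step 3
Reactants: 3 (R)-tributyl{[(2,4,4-trimethylcyclohex-2-en-1-yl)oxy]methyl}stannane
Product: 5 (S)-α-cyclogeraniol, via lithiomethyl ether 4 (not isolated)
Conditions: n-BuLi, THF, −78 °C; then H2O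
Reagents that add atoms: none
Why: Tin–lithium exchange frees the unstabilised α-alkoxy carbanion 4, which undergoes the Still–Wittig [2,3]-sigmatropic rearrangement through a five-membered envelope on the ring face that bears oxygen, so that the C–O stereocentre is traded suprafacially for the new C6–C7 bond [(R) in 3 becomes (S) in 5] and the double bond lands at C4=C5 as in ring A of the target.

Step 4
Reactants: 5 (S)-α-cyclogeraniol
Product: 6 (S)-α-cyclocitral
Conditions: Dess–Martin periodinane, CH2Cl2, 0 °C
Reagents that add atoms: none
Why: Dess–Martin oxidation works without strong acid or base, which should keep the β,γ-unsaturated aldehyde from epimerising at C6 or slipping into conjugation.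

Step 5
Reactants: 6 (S)-α-cyclocitral
Product: 7 (6S)-6-[(E)-2-iodoethenyl]-1,5,5-trimethylcyclohex-1-ene
Conditions: CrCl2, CHI3, THF, 0 → 23 °C, dark; then H2O
Reagents that add atoms: iodoform, IC(I)I
Why: Takai olefination: the gem-dichromium carbenoid from CHI3 and divalent chromium adds to the aldehyde and eliminates with the bulky ring and iodine apart, which should give the (E)-iodide, and the weakly basic reagent leaves C6 untouched.

Step 6
Reactants: 8 (3E,5E)-pseudoionone
Product: 9 vinyl-ψ-ionol (racemic)
Conditions: CH2=CHMgBr, THF, −20 → 0 °C; then H2O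
Reagents that add atoms: vinylmagnesium bromide, C=C[Mg]Br
Why: Grignard 1,2-addition to the dienone carbonyl, favoured for the hard vinyl reagent at low temperature; the new tertiary carbinol centre is racemic and is erased in step 7.

Step 7
Reactants: 9 vinyl-ψ-ionol (racemic)
Product: 10 [(2E,4E,6E)-3,7,11-trimethyldodeca-2,4,6,10-tetraen-1-yl]triphenylphosphonium bromide
Conditions: PPh3·HBr, MeOH, 23 °C; recrystallisation
Reagents that add atoms: triphenylphosphine hydrobromide, [Br-].c1ccc(cc1)[PH+](c1ccccc1)c1ccccc1
Why: Acid ionises the tertiary doubly allylic alcohol and PPh3 captures the delocalised cation at its unhindered primary terminus C11′ (SN1′-type allylic transposition, the classical Wittig salt formation from vinyl carbinols), giving mainly the (E)-C9′=C10′ bond, and crystallisation should remove Z isomers.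

Step 8
Reactants: 10 C15 phosphonium bromide; 11 (2E,4E,6E)-2,7-dimethylocta-2,4,6-trienedial
Product: 13 all-E apo-12′-lycopenal, via C15 ylide 12 (not isolated)
Conditions: NaOMe, CH2Cl2/MeOH, 0 → 23 °C, 11 in excess; then heptane, reflux; crystallisation
Reagents that add atoms: none
Why: Wittig olefination of one aldehyde group of the symmetrical dialdehyde, held at the mono stage by the excess of 11 and by the lower electrophilicity of the longer polyenal 13; the new disubstituted C11′=C12′ bond forms as an E/Z mixture that heating should equilibrate to E.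

Step 9
Reactants: 13 all-E apo-12′-lycopenal
Product: 15 all-E apo-10′-lycopenal, via dioxolane acetal 14 (not isolated)
Conditions: (1,3-dioxolan-2-ylmethyl)triphenylphosphonium bromide, KOt-Bu, THF, 0 → 23 °C; then oxalic acid (cat.), THF/H2O, 23 °C
Reagents that add atoms: (1,3-dioxolan-2-ylmethyl)triphenylphosphonium bromide, [Br-].C1COC(C[P+](c2ccccc2)(c2ccccc2)c2ccccc2)O1; water, O
Why: Wittig two-carbon homologation with a masked formylmethylene ylide avoids repeated chain extension, and mild acid both frees the aldehyde and equilibrates the new α,β-bond C11=C12 to E.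

Step 10
Reactants: 16 1,1-bis(pinacolboryl)ethane; 15 all-E apo-10′-lycopenal; 7 (6S)-6-[(E)-2-iodoethenyl]-1,5,5-trimethylcyclohex-1-ene
Product: 19 (6S)-ε,ψ-carotene, via lithiated diborylethane 17 (not isolated), via nonaenyl boronate 18 (not isolated)
Conditions: 16, lithium 2,2,6,6-tetramethylpiperidide (LiTMP), THF, 0 °C; 15, −78 → 0 °C; then 7, Pd(OAc)2 (5 mol %), SPhos (10 mol %), aq K3PO4, THF, 23–35 °C, argon, dark
Reagents that add atoms: none
Why: LiTMP removes the C–H proton of 16 that is acidified by two vacant boron p orbitals, carbanion 17 adds 1,2 to the C10 aldehyde of 15, the alkoxide closes onto one of the two diastereotopic boryl groups and the four-membered oxaboretanide collapses by syn B–O elimination to create C9=C10 and leave boronate 18; after addition of base, 7 and the catalyst, oxidative addition of zerovalent palladium into the C8–I bond, transmetalation of the base-activated C9–B bond and reductive elimination form the C8–C9 bond with retention at both alkene partners. The closest known reaction types are the boron–Wittig olefination of aldehydes with lithiated 1,1-diborylalkanes to trisubstituted alkenyl boronates and the Suzuki–Miyaura coupling of alkenyl iodides with polyenyl boronates under Pd(OAc)2/SPhos; the two are telescoped because a nonaenyl boronate is prone to protodeboronation and oxidation on isolation. No ring is closed and no stereocentre is created: C6 comes in with 7 and should be safe, because its doubly allylic C–H meets nothing stronger than aqueous phosphate near room temperature, far from the hot alkoxide regime that moves C4=C5 into conjugation. The selectivity needed is geometric: C9=C10 must form with boron (later C8) trans to C11, which the substrate should secure because in the oxaboretanide the polyenyl residue on C10 avoids the pinacol boronate that stays on C9 and lies next to the small methyl group, while C7=C8 keeps the E geometry set in step 5. Chemoselectivity rests on the order of addition: the aldehyde is consumed before palladium is added, 16 is used in no more than a slight excess so that little sp3 gem-diboron reagent is left to compete for 7, and the trisubstituted C1′=C2′ and C4=C5 alkenes are inert to all reagents. In one flask the operation should thus deliver one C=C bond, the C8–C9 bond, the C19 methyl branch and the complete decaene from an aldehyde, an iodide and a two-carbon reagent.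

Compound list
1 | 2,4,4-trimethylcyclohex-2-en-1-one | O=C1CCC(C)(C)C=C1C | starting material
2 | (R)-2,4,4-trimethylcyclohex-2-en-1-ol | O[C@@H]1CCC(C)(C)C=C1C | intermediate
3 | (R)-tributyl{[(2,4,4-trimethylcyclohex-2-en-1-yl)oxy]methyl}stannane | CCCC[Sn](CCCC)(CCCC)CO[C@@H]1CCC(C)(C)C=C1C | intermediate
4 | (R)-{[(2,4,4-trimethylcyclohex-2-en-1-yl)oxy]methyl}lithium (lithiomethyl ether) | [Li]CO[C@@H]1CCC(C)(C)C=C1C | intermediate
5 | (S)-α-cyclogeraniol, [(1S)-2,6,6-trimethylcyclohex-2-en-1-yl]methanol | OC[C@@H]1C(C)=CCCC1(C)C | intermediate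
6 | (S)-α-cyclocitral, (1S)-2,6,6-trimethylcyclohex-2-ene-1-carbaldehyde | O=C[C@@H]1C(C)=CCCC1(C)C | intermediate
7 | (6S)-6-[(E)-2-iodoethenyl]-1,5,5-trimethylcyclohex-1-ene | I/C=C/[C@@H]1C(C)=CCCC1(C)C | intermediate
8 | (3E,5E)-pseudoionone, (3E,5E)-6,10-dimethylundeca-3,5,9-trien-2-one | CC(C)=CCC/C(C)=C/C=C/C(C)=O | starting material
9 | vinyl-ψ-ionol, (4E,6E)-3,7,11-trimethyldodeca-1,4,6,10-tetraen-3-ol, racemic | CC(C)=CCC/C(C)=C/C=C/C(C)(O)C=C | intermediate
10 | [(2E,4E,6E)-3,7,11-trimethyldodeca-2,4,6,10-tetraen-1-yl]triphenylphosphonium bromide | CC(C)=CCC/C(C)=C/C=C/C(C)=C/C[P+](c1ccccc1)(c1ccccc1)c1ccccc1.[Br-] | intermediate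
11 | (2E,4E,6E)-2,7-dimethylocta-2,4,6-trienedial (C10 dialdehyde) | O=C/C(C)=C/C=C/C=C(C)/C=O | starting material
12 | C15 ylide, [(2E,4E,6E)-3,7,11-trimethyldodeca-2,4,6,10-tetraenylidene]triphenylphosphorane | CC(C)=CCC/C(C)=C/C=C/C(C)=C/C=P(c1ccccc1)(c1ccccc1)c1ccccc1 | intermediate
13 | all-E apo-12′-lycopenal, 2,7,11,15,19-pentamethylicosa-2,4,6,8,10,12,14,18-octaenal | CC(C)=CCC/C(C)=C/C=C/C(C)=C/C=C/C(C)=C/C=C/C=C(C)/C=O | intermediate
14 | ethylene acetal of apo-10′-lycopenal, E/Z mixture at the new C11=C12 bond (that bond drawn without descriptor) | CC(C)=CCC/C(C)=C/C=C/C(C)=C/C=C/C(C)=C/C=C/C=C(C)/C=CC1OCCO1 | intermediate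
15 | all-E apo-10′-lycopenal, 4,9,13,17,21-pentamethyldocosa-2,4,6,8,10,12,14,16,20-nonaenal | CC(C)=CCC/C(C)=C/C=C/C(C)=C/C=C/C(C)=C/C=C/C=C(C)/C=C/C=O | intermediate
16 | 1,1-bis(pinacolboryl)ethane, 2,2′-(ethane-1,1-diyl)bis(4,4,5,5-tetramethyl-1,3,2-dioxaborolane) | CC(B1OC(C)(C)C(C)(C)O1)B1OC(C)(C)C(C)(C)O1 | starting material
17 | 1-lithio-1,1-bis(pinacolboryl)ethane | [Li]C(C)(B1OC(C)(C)C(C)(C)O1)B1OC(C)(C)C(C)(C)O1 | intermediate
18 | C29 nonaenyl pinacol boronate, Bpin on C9 and trans to C11 (chain geometry as in the target; Z by the CIP rule because C outranks B) | CC(C)=CCC/C(C)=C/C=C/C(C)=C/C=C/C(C)=C/C=C/C=C(C)/C=C/C=C(C)/B1OC(C)(C)C(C)(C)O1 | intermediate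
19 | (6S)-ε,ψ-carotene [(6S)-δ-carotene] | CC(C)=CCC/C(C)=C/C=C/C(C)=C/C=C/C(C)=C/C=C/C=C(C)/C=C/C=C(C)/C=C/[C@@H]1C(C)=CCCC1(C)C | target

Total step count: 10. Longest linear sequence: 6 steps (steps 1–5 and 10); the polyenal branch has 5 (steps 6–10).

Steps most likely to fail

Risk 1, step 10. Two things may go wrong: E/Z control in the B–O elimination may erode because the residue on C10 is a flat polyenyl group, and the boronate may undergo protodeboronation before transmetalation.
- The fallback sets out from 15 and 7 and comes back at 19.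
- It lets the steric difference between two C–Br bonds decide the C9=C10 geometry, instead of an elimination.
- Ramirez olefination of 15 (CBr4, PPh3, Zn, CH2Cl2, 0 °C) should give the C28 1,1-dibromide F1.
- Iodine–lithium exchange on 7 (t-BuLi, Et2O, −78 °C) gives the alkenyllithium F2, and ZnCl2 converts it into the alkenylzinc chloride F3.
- Negishi coupling of F1 with F3 under PdCl2(DPEphos) in THF at 0–23 °C should replace only the less hindered C–Br bond trans to C11. This forms C8–C9 and gives the (9Z)-9-bromo-19-nor polyene F4.
- A second Negishi coupling with MeZnCl under Pd(P(t-Bu)3)2 installs C19 and gives 19. The bulky monophosphine is chosen because it keeps the configuration of 2-bromo-1,3-dienes, whereas chelating phosphines allow inversion.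

Risk 2, step 3. The [1,2]-shift may compete, and attack of the carbanion on the alkene carbon next to the quaternary centre may be slow, so that protonated or decomposed ether accumulates.
- The fallback sets out from 2 and comes back at 6.
- Heating 2 with N,N-dimethylformamide dimethyl acetal (xylene, reflux) exchanges one methoxy group for the allylic alkoxide.
- Loss of methanol gives an alkoxy(dimethylamino)carbene, which undergoes a neutral, suprafacial [2,3]-shift to (1S)-N,N,2,6,6-pentamethylcyclohex-2-ene-1-carboxamide F5.
- Partial reduction of the tertiary amide with Cp2Zr(H)Cl (THF, 23 °C; then H2O) gives 6, so that tin, organolithium and the separate oxidation are all bypassed.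

Risk 3, step 5. Addition of the gem-dichromium reagent to the hindered aldehyde may be slow, giving Lewis acidic trivalent chromium time to epimerise C6 or move the ring double bond into conjugation.
- The fallback sets out from 6 and comes back at 7.
- Ramirez olefination (CBr4, PPh3, Zn, CH2Cl2, 0 °C) gives the dibromo-olefin F6.
- n-BuLi (2 equiv, THF, −78 °C) converts it by the Corey–Fuchs sequence into the lithium acetylide F7, and water gives the terminal alkyne F8.
- Syn hydrozirconation with Cp2Zr(H)Cl (THF, 23 °C) gives the (E)-alkenylzirconocene chloride F9, and iodinolysis with I2 at 0 °C should give 7 with retention.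

Further compounds
F1 | step 10 | all-E C28 1,1-dibromide (dibromomethylene derivative of apo-10′-lycopenal) | CC(C)=CCC/C(C)=C/C=C/C(C)=C/C=C/C(C)=C/C=C/C=C(C)/C=C/C=C(Br)Br
F2 | step 10 | (E)-2-[(1S)-2,6,6-trimethylcyclohex-2-en-1-yl]ethenyllithium | [Li]/C=C/[C@@H]1C(C)=CCCC1(C)C
F3 | step 10 | (E)-2-[(1S)-2,6,6-trimethylcyclohex-2-en-1-yl]ethenylzinc chloride | Cl[Zn]/C=C/[C@@H]1C(C)=CCCC1(C)C
F4 | step 10 | (6S,9Z)-9-bromo-19-nor-ε,ψ-carotene | CC(C)=CCC/C(C)=C/C=C/C(C)=C/C=C/C(C)=C/C=C/C=C(C)/C=C/C=C(Br)/C=C/[C@@H]1C(C)=CCCC1(C)C
F5 | step 3 | (1S)-N,N,2,6,6-pentamethylcyclohex-2-ene-1-carboxamide | CN(C)C(=O)[C@@H]1C(C)=CCCC1(C)C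
F6 | step 5 | (6S)-6-(2,2-dibromoethenyl)-1,5,5-trimethylcyclohex-1-ene | BrC(Br)=C[C@@H]1C(C)=CCCC1(C)C
F7 | step 5 | lithium acetylide of (6R)-6-ethynyl-1,5,5-trimethylcyclohex-1-ene | [Li]C#C[C@@H]1C(C)=CCCC1(C)C
F8 | step 5 | (6R)-6-ethynyl-1,5,5-trimethylcyclohex-1-ene (same spatial arrangement at C6; descriptor changes by the CIP rule) | C#C[C@@H]1C(C)=CCCC1(C)C
F9 | step 5 | chlorobis(cyclopentadienyl){(E)-2-[(1S)-2,6,6-trimethylcyclohex-2-en-1-yl]ethenyl}zirconium (cyclopentadienyl rings drawn σ-bonded) | Cl[Zr](/C=C/[C@@H]1C(C)=CCCC1(C)C)(C2C=CC=C2)C3C=CC=C3
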